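The runs stem from a simulated flask with made-up constants; scatter was added.

The ratio to follow is target gained per trapped intermediate gained. Take it as a selectivity factor a divided by the fraction of capture agent left; added up over a run, this gives target, counted against the charge of capture agent, = a·ln(charged/left).

| flask | substrate | partner | capture agent | free catalyst | remark | time |
|---|---|---|---|---|---|---|
| dusk | 0.20 M | 3 equiv | 0.20 M | 0.025 mol% | run made earlier |  |
| flask | 0.20 M | 3.00 equiv | 0.200 M | 0.05 mol% |  | 3.0 d |

- dusk (time / h: target / %, trapped intermediate / %): 1.00: 2, 11; 2.00: 8, 22; 4.00: 14, 41; 8.00: 28, 52; 15.0: 34, 58

(readings scatter by 1.5 percentage points)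

1. share of target in target plus trapped intermediate at 30 min
2. share of target in target plus trapped intermediate at 3.0 d

- no earlier run changes the charge of free catalyst; that part of a forecast is a guess

With capture agent charged equal to substrate, the dusk reading at 15.0 h puts a, the ratio at full [capture agent], at 0.392, with the scatter of that reading. No earlier run varies free catalyst, so the next step is a guess: if target needs free catalyst and trapping does not, a scales with the loading, to 0.784 in this flask.

At the start the share is a divided by one plus a, 43.9 %, and I take that as my number for 30 min, early in the run. For the end I take target and trapped intermediate to make up the substrate charged; with capture agent charged equal to substrate, the fraction of capture agent left then equals the fraction of target. A trial of 0.5 returns 0.543, and halfway lies 52.2 %, my number for 3.0 d.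

The forecast says 24 % and 40 %, from “a common intermediate partitioning between partner (3 equiv, barely depleted) and a stoichiometric capture agent that is being used up”. My numbers stand higher than the forecast's; mine rest on the guess that a grows with the loading.

The flask gives 40.8 % and 49.2 %.

    substrate + free catalyst → free catalyst + open intermediate (k = 44000 L mol⁻¹ h⁻¹)
    free catalyst + open intermediate ⇌ catalyst intermediate (K = 72.0 L mol⁻¹, k = 7400 L mol⁻¹ h⁻¹)
    partner + catalyst intermediate → free catalyst + target (k = 430 L mol⁻¹ h⁻¹)
    open intermediate + capture agent → trapped intermediate (k = 1.50 L mol⁻¹ h⁻¹)
    open intermediate → side product (k = 0.0140 h⁻¹)

This flask's end state, target 47.7 % with capture agent 50.8 % left, gives a = 0.705, less than the 0.784 I carried. At 0.0136 d in this flask, open intermediate goes to trapped intermediate 1.1 times as fast as it joins free catalyst to form catalyst intermediate, that reversible step's forward rate alone. Over the run in this flask, backward turnover of that step is 30 % of the forward one.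

For a neighbour charged with 0.50 M of capture agent, the carried a, scaled to this flask's loading and to that charge, becomes 0.314, which as before gives 23.9 % for 30 min; a trial at that share and the halfway step give 26.2 % for 3.0 d. That neighbour computes to 22.4 % at 30 min and 27.2 % at 3.0 d.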